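**Plan**

- Retrosynthesis cuts C8–C15 together with the C9–O bond of the 9,11-oxirane (one radical chain event), then the C6 acetal, the C11–O/C7–O pair (a vinyl oxirane), the C ring (C9=C11 and C13–C14), C9–C10 (a [3,3] shift) and the A ring.
- Forward order: A ring by Michael/aldol annulation; quaternary C10 by Johnson–Claisen; C ring by aminocatalytic Michael/aldol annulation; C7 by sulfonium ylide and C11–OOtBu by SN1′ opening; B-ring lactol (kept as methyl acetal); 1,2-diacetate; ring D plus oxirane; C17 methylene; free lactol.
- Stereochemistry: the C2 carbinol from CBS reduction (C5 fixed trans in the same alcohol) is relayed to C10 by the suprafacial [3,3] shift; C13 comes from the aminocatalyst; C11 from axial capture trans to the C13 chain; C1/C2 from hydride on the β face; C8 and C9 arise in the key step from C13 and C11; C6 is thermodynamic.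
- Enabling feature: C8 sits between the ketone carbon C15 and C9, whose oxygen bridges to C11. An allylic C11–O–O bond beside a C8=C9 alkene lets the C9 radical formed by acyl attack on C8 close the oxirane, so ring D, the quaternary C8 and the 9α,11α-oxirane form together.

Key step: step 18

Remark: ent-kaurane locants are used (C6 = acetal carbon, C7 = OCH2, C15 = ketone carbon, C17 = exocyclic CH2; α = face of the C10 methyl). The lactol carbon C6 is assumed to settle to the drawn anomer by ring–chain equilibration, and the earlier acetals are drawn with that configuration although they may be anomeric mixtures.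

Step 1
Reactants: 1 mesityl oxide; 2 ethyl acetoacetate
Product: 3 ethyl 2,6,6-trimethyl-4-oxocyclohex-2-ene-1-carboxylate (racemic)
Conditions: BF3·OEt2, neat, 0 °C → rt
Reagents that add atoms: none
Why: Lewis-acid Michael addition of the acetoacetate α-carbon to the β-carbon of mesityl oxide (C4 becomes quaternary) followed by intramolecular aldol condensation of the methyl ketone onto the acetoacetate ketone (Robinson-type annulation) should give the ring A enone with C6 and C20 in place; C5 is racemic and epimerisable.

Step 2
Reactants: 3 ethyl 2,6,6-trimethyl-4-oxocyclohex-2-ene-1-carboxylate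
Product: 4 ethyl (1R,4R)-4-hydroxy-2,6,6-trimethylcyclohex-2-ene-1-carboxylate (trans; C2–OH β, C5–CO2Et α)
Conditions: (S)-Me-CBS (20 mol%), BH3·SMe2, toluene, −30 °C; MeOH; chromatography
Reagents that add atoms: none
Why: Corey–Bakshi–Shibata reduction with the alkenyl arm as the large group should give the (4R)-carbinol from both enantiomers of 3; the trans isomer 4 is separated from its cis C5-epimer, which can be re-oxidised and recycled because C5 of 3 racemises through its dienol, so at most half of 3 is converted per pass.

Step 3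
Reactants: 4 trans hydroxy ester; 5 triethyl orthoacetate
Product: 7 ethyl (1R,2R)-2-(2-ethoxy-2-oxoethyl)-2,6,6-trimethylcyclohex-3-ene-1-carboxylate, via ketene acetal 6 (not isolated)
Conditions: EtCO2H (10 mol%), xylenes, 140 °C, distil off EtOH
Reagents that add atoms: none
Why: Johnson–Claisen rearrangement through a [3,3] shift of the ketene acetal delivers C9 to C10 on the face that carried the C2–O bond (β, anti to the C5 ester), so the carbinol configuration is transferred to the quaternary C10 (methyl α) and the alkene moves to C1=C2.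

Step 4
Reactants: 7 diester; 8 tert-butyl acetate
Product: 9 tert-butyl 4-[(1R,6R)-6-(ethoxycarbonyl)-1,5,5-trimethylcyclohex-2-en-1-yl]-3-oxobutanoate
Conditions: LDA, tert-butyl acetate, THF, −78 °C; then 7, −78 → −40 °C; aq NH4Cl
Reagents that add atoms: none
Why: crossed Claisen condensation in which lithio tert-butyl acetate attacks only the unhindered CH2CO2Et group, the ring ester being flanked by two quaternary carbons and its C5–H not being removed at this temperature.

Step 5
Reactants: 10 but-3-en-1-ol
Product: 11 tert-butyl(but-3-en-1-yloxy)diphenylsilane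
Conditions: TBDPSCl, imidazole, CH2Cl2, rt
Reagents that add atoms: tert-butyl(chloro)diphenylsilane CC(C)(C)[Si](Cl)(c1ccccc1)c1ccccc1
Why: routine silylation of a primary alcohol; the TBDPS ether is chosen to survive the acidic steps 7, 9 and 11.

Step 6
Reactants: 11 silyl ether; 12 crotonaldehyde
Product: 13 (E)-5-[(tert-butyldiphenylsilyl)oxy]pent-2-enal
Conditions: Hoveyda–Grubbs II catalyst (2 mol%), crotonaldehyde (5 equiv), CH2Cl2, 40 °C
Reagents that add atoms: none
Why: olefin cross-metathesis of a terminal alkene with an enal partner should give the E-enal with loss of propene.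

Step 7
Reactants: 9 β-keto ester; 13 enal
Product: 15 ethyl (1R,2R)-2-{(4S)-4-[2-(tert-butyldiphenylsilyloxy)ethyl]-6-oxocyclohex-1-en-1-yl}-2,6,6-trimethylcyclohex-3-ene-1-carboxylate, via Michael adduct 14 (not isolated)
Conditions: (S)-2-{bis[3,5-bis(trifluoromethyl)phenyl](trimethylsilyloxy)methyl}pyrrolidine (10 mol%), PhCO2H (10 mol%), toluene, rt; then p-TsOH·H2O (40 mol%), toluene, 80 °C
Reagents that add atoms: none
Why: iminium-catalysed Michael addition of the active methylene C14 to the enal (attack anti to the shielding group of the (S)-catalyst sets (R)-C13), then acid-mediated intramolecular aldol condensation of C9 onto the aldehyde C11 with loss of isobutene and CO2 (aminocatalytic Robinson-type annulation) should build ring C as the C8 enone, the remote C10 centre not interfering.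

Step 8
Reactants: 15 enone
Product: 16 vinyl oxirane (spiro-epoxide at C8 with C7 as the oxirane CH2; both C8 epimers)
Conditions: Me3S+ I−, KHMDS, THF, −20 → 0 °C
Reagents that add atoms: trimethylsulfonium iodide C[S+](C)C.[I-]
Why: Corey–Chaykovsky epoxidation, in which the unstabilised sulfonium ylide adds 1,2 to the enone carbonyl and closes the oxirane; the new C8 centre is inconsequential because it is destroyed in step 9.

Step 9
Reactants: 16 vinyl oxirane
Product: 17 allylic peroxide (C8=C9 alkene, C7 CH2OH, 11α-OOtBu trans to the C13 side chain)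
Conditions: anhydrous tBuOOH (5 equiv, decane), Sc(OTf)3 (5 mol%), CH2Cl2, −40 → −10 °C
Reagents that add atoms: tert-butyl hydroperoxide CC(C)(C)OO
Why: Proposed new method: the Lewis acid ionises the tertiary allylic C8–O bond of the vinyl oxirane to a cyclohexenyl cation (C8–C9–C11) that the hydroperoxide captures at the unhindered secondary terminus C11 by axial attack anti to the pseudo-equatorial C13 side chain (1,3-trans, C11–O α), which gives the tetrasubstituted C8=C9 alkene and frees the C7 hydroxyl; the closest known reaction types are the acid-catalysed opening of epoxides by hydroperoxides and the SN1′ (1,4) alcoholysis of vinyl epoxides.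

Step 10
Reactants: 17 allylic peroxide
Product: 18 lactol (seven-membered C6 hemiacetal closed onto the C7 oxygen)
Conditions: DIBAL-H (3.5 equiv), CH2Cl2, −78 °C; Rochelle salt
Reagents that add atoms: none
Why: partial reduction of the hindered ester should stop at the aluminium hemiacetal chelated by the C7 alkoxide, and the hydroxy aldehyde set free on work-up closes to the lactol; hindered dialkyl peroxides are known to survive aluminium hydride reduction of a neighbouring ester or lactone at this temperature.

Step 11
Reactants: 18 lactol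
Product: 19 methyl acetal
Conditions: MeOH, PPTS (10 mol%), rt
Reagents that add atoms: methanol CO
Why: acid-catalysed acetalisation through the cyclic oxocarbenium ion protects C6 for the oxidations that follow, under conditions too mild to ionise the allylic peroxide.

Step 12
Reactants: 19 methyl acetal
Product: 20 1β,2β-diol (either cis-diol serves)
Conditions: OsO4 (5 mol%), NMO, acetone/H2O, rt
Reagents that add atoms: osmium tetroxide O=[Os](=O)(=O)=O; N-methylmorpholine N-oxide C[N+]1([O-])CCOCC1; water O
Why: Upjohn dihydroxylation should touch only the cis-disubstituted C1=C2 alkene, the tetrasubstituted C8=C9 alkene being shielded by C10; attack anti to the axial C20 methyl is expected, but the diol configuration is erased in step 13.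

Step 13
Reactants: 20 diol
Product: 21 diosphenol (C1 ketone, C2 enol toward C3)
Conditions: IBX (4 equiv), DMSO, rt → 40 °C
Reagents that add atoms: none
Why: IBX oxidises vicinal diols to 1,2-diones without C–C cleavage, and the dione can enolise only toward C3 because C10 is quaternary.

Step 14
Reactants: 21 diosphenol
Product: 22 1α,2α-diol
Conditions: NaBH4, MeOH, −20 → 0 °C
Reagents that add atoms: none
Why: borohydride reduction in which hydride reaches C1 axially from the β face (anti to the axial C20 methyl) and, after ketonisation, C2 from the β face (the α face is blocked by the syn-axial C20 and C19 methyls), so both hydroxyls should end up α; dialkyl peroxides are inert to NaBH4.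

Step 15
Reactants: 22 cis-diol
Product: 23 1α,2α-diacetate
Conditions: Ac2O, DMAP, pyridine, 50 °C
Reagents that add atoms: acetic anhydride CC(=O)OC(C)=O
Why: DMAP-catalysed acetylation, forced for the axial C2 hydroxyl, installs both acetates of the target.

Step 16
Reactants: 23 diacetate
Product: 24 primary alcohol (C15–OH)
Conditions: HF·pyridine, pyridine/THF, 0 °C → rt
Reagents that add atoms: none
Why: buffered fluoride desilylation leaves the acetates, the methyl acetal and the peroxide untouched.

Step 17
Reactants: 24 alcohol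
Product: 25 aldehyde (C13–CH2–CHO)
Conditions: Dess–Martin periodinane, CH2Cl2, 0 °C → rt
Reagents that add atoms: none
Why: Dess–Martin oxidation of the only free hydroxyl is neutral enough for the peroxide and the acetal.

Step 18
Reactants: 25 aldehyde
Product: 26 9α,11α-epoxy-15-ketone (ring D closed, C16 still CH2)
Conditions: di-tert-butyl hyponitrite (10 mol%, two portions), degassed benzene (0.01 M), 45 °C
Reagents that add atoms: none
Why: Proposed new method: tert-butoxyl radicals from the initiator abstract the formyl hydrogen of 25; the C15 acyl radical adds to C8 of the C8=C9 alkene (5-exo-trig, closing ring D), and the tertiary C9 radical attacks the proximal peroxide oxygen on C11 (3-exo-tet homolytic substitution at oxygen, closing the oxirane) and expels tert-butoxyl, which carries the chain, so the step is a redox-neutral isomerisation releasing only tert-butanol. The closest known reaction types are the alkoxyl- or thiol-initiated acyl radical cyclisation of alkenals and the radical-induced decomposition of allylic tert-butyl peroxides to oxiranes after radical addition to the alkene. C8 is set by the tether, since the β-oriented CH2C(=O)• arm on C13 can reach only the β face of C8 and gives the cis-bridged bicyclo[3.2.1]octanone. C9 is set by C11, since the oxirane can close only on the face that carries the C11–O bond (α). The step needs attack at C8 rather than C9, secured by the 5-exo preference and by C9 being neopentylic to quaternary C10, and oxirane closure faster than hydrogen transfer or decarbonylation, secured by high dilution, the unimolecular substitution step and the slow CO loss of a primary acyl radical.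

Step 19
Reactants: 26 epoxy ketone
Product: 29 16-methylene ketone (methyl acetal of the target), via Mannich base 27 (not isolated), via methiodide 28 (not isolated)
Conditions: LiHMDS (1.1 equiv), THF, −78 °C; CH2=NMe2+ I−, −78 → 0 °C; then MeI, CH2Cl2, rt; then aq NaHCO3
Reagents that add atoms: Eschenmoser's salt C=[N+](C)C.[I-]
Why: Mannich methylenation of the only enolisable ketone position C16 (C8 is quaternary; the ketone is deprotonated faster than the acetates at −78 °C), followed by quaternisation and E1cB loss of trimethylamine, should give the exocyclic enone.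

Step 20
Reactants: 29 methyl acetal
Product: 30 CNP0224512.1 (target)
Conditions: 0.2 M HCl, THF/H2O, 0 °C → rt
Reagents that add atoms: water O
Why: mild acid hydrolysis of the 2-alkoxyoxepane-type acetal should be much faster than opening of the hindered oxirane, and the lactol should settle to the drawn C6 anomer by ring–chain equilibration.

**Compound list**

1 | mesityl oxide | CC(=O)C=C(C)C | starting material
2 | ethyl acetoacetate | CCOC(=O)CC(C)=O | starting material
3 | ethyl 2,6,6-trimethyl-4-oxocyclohex-2-ene-1-carboxylate (racemic) | CCOC(=O)C1C(C)=CC(=O)CC1(C)C | intermediate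
4 | ethyl (1R,4R)-4-hydroxy-2,6,6-trimethylcyclohex-2-ene-1-carboxylate | CCOC(=O)[C@H]1C(C)=C[C@H](O)CC1(C)C | intermediate
5 | triethyl orthoacetate | CC(OCC)(OCC)OCC | starting material
6 | ketene acetal (O-ethyl O-allyl ketene acetal of 4) | CCOC(=O)[C@H]1C(C)=C[C@H](OC(=C)OCC)CC1(C)C | intermediate
7 | ethyl (1R,2R)-2-(2-ethoxy-2-oxoethyl)-2,6,6-trimethylcyclohex-3-ene-1-carboxylate | CCOC(=O)C[C@]1(C)C=CCC(C)(C)[C@H]1C(=O)OCC | intermediate
8 | tert-butyl acetate | CC(=O)OC(C)(C)C | starting material
9 | tert-butyl 4-[(1R,6R)-6-(ethoxycarbonyl)-1,5,5-trimethylcyclohex-2-en-1-yl]-3-oxobutanoate | CC(C)(C)OC(=O)CC(=O)C[C@]1(C)C=CCC(C)(C)[C@H]1C(=O)OCC | intermediate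
10 | but-3-en-1-ol | C=CCCO | starting material
11 | tert-butyl(but-3-en-1-yloxy)diphenylsilane | C=CCCO[Si](c1ccccc1)(c1ccccc1)C(C)(C)C | intermediate
12 | crotonaldehyde | C/C=C/C=O | starting material
13 | (E)-5-[(tert-butyldiphenylsilyl)oxy]pent-2-enal | O=C/C=C/CCO[Si](c1ccccc1)(c1ccccc1)C(C)(C)C | intermediate
14 | Michael adduct (β-keto ester alkylated at C14 by the (R)-C13 aldehyde chain; C14 epimers) | O=CC[C@@H](CCO[Si](c1ccccc1)(c1ccccc1)C(C)(C)C)C(C(=O)OC(C)(C)C)C(=O)C[C@]1(C)C=CCC(C)(C)[C@H]1C(=O)OCC | intermediate
15 | ethyl (1R,2R)-2-{(4S)-4-[2-(tert-butyldiphenylsilyloxy)ethyl]-6-oxocyclohex-1-en-1-yl}-2,6,6-trimethylcyclohex-3-ene-1-carboxylate | CCOC(=O)[C@@H]1C(C)(C)CC=C[C@@]1(C)C1=CC[C@@H](CCO[Si](c2ccccc2)(c2ccccc2)C(C)(C)C)CC1=O | intermediate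
16 | vinyl oxirane (spiro-epoxide of 15 at C8; both C8 epimers) | CCOC(=O)[C@@H]1C(C)(C)CC=C[C@@]1(C)C1=CC[C@@H](CCO[Si](c2ccccc2)(c2ccccc2)C(C)(C)C)CC12CO2 | intermediate
17 | allylic peroxide (C8=C9, C7 CH2OH, 11α-OOtBu, C5 ethyl ester) | CCOC(=O)[C@@H]1C(C)(C)CC=C[C@@]1(C)C1=C(CO)C[C@H](CCO[Si](c2ccccc2)(c2ccccc2)C(C)(C)C)C[C@H]1OOC(C)(C)C | intermediate
18 | tricyclic lactol (A/B/C rings; C6 hemiacetal, Δ1, Δ8(9), 11α-OOtBu) | O[C@@H]1OCC2=C([C@]3(C)C=CCC(C)(C)[C@@H]13)[C@H](OOC(C)(C)C)C[C@@H](CCO[Si](c4ccccc4)(c4ccccc4)C(C)(C)C)C2 | intermediate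
19 | methyl acetal of 18 | CO[C@@H]1OCC2=C([C@]3(C)C=CCC(C)(C)[C@@H]13)[C@H](OOC(C)(C)C)C[C@@H](CCO[Si](c4ccccc4)(c4ccccc4)C(C)(C)C)C2 | intermediate
20 | 1β,2β-diol | CO[C@@H]1OCC2=C([C@]3(C)[C@H](O)[C@H](O)CC(C)(C)[C@@H]13)[C@H](OOC(C)(C)C)C[C@@H](CCO[Si](c4ccccc4)(c4ccccc4)C(C)(C)C)C2 | intermediate
21 | diosphenol (1-oxo-2-hydroxy-Δ2) | CO[C@@H]1OCC2=C([C@]3(C)C(=O)C(O)=CC(C)(C)[C@@H]13)[C@H](OOC(C)(C)C)C[C@@H](CCO[Si](c4ccccc4)(c4ccccc4)C(C)(C)C)C2 | intermediate
22 | 1α,2α-diol | CO[C@@H]1OCC2=C([C@]3(C)[C@@H](O)[C@@H](O)CC(C)(C)[C@@H]13)[C@H](OOC(C)(C)C)C[C@@H](CCO[Si](c4ccccc4)(c4ccccc4)C(C)(C)C)C2 | intermediate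
23 | 1α,2α-diacetate | CO[C@@H]1OCC2=C([C@]3(C)[C@@H](OC(C)=O)[C@@H](OC(C)=O)CC(C)(C)[C@@H]13)[C@H](OOC(C)(C)C)C[C@@H](CCO[Si](c4ccccc4)(c4ccccc4)C(C)(C)C)C2 | intermediate
24 | primary alcohol (C15–OH) | CO[C@@H]1OCC2=C([C@]3(C)[C@@H](OC(C)=O)[C@@H](OC(C)=O)CC(C)(C)[C@@H]13)[C@H](OOC(C)(C)C)C[C@@H](CCO)C2 | intermediate
25 | aldehyde (key-step precursor) | CO[C@@H]1OCC2=C([C@]3(C)[C@@H](OC(C)=O)[C@@H](OC(C)=O)CC(C)(C)[C@@H]13)[C@H](OOC(C)(C)C)C[C@@H](CC=O)C2 | intermediate
26 | 9α,11α-epoxy-15-ketone (C16 CH2, C6 OMe) | C1C(=O)[C@@]23CO[C@@H](OC)[C@@H]4C(C)(C)C[C@H](OC(C)=O)[C@H](OC(C)=O)[C@@]4(C)[C@]24O[C@@H]4C[C@@H]1C3 | intermediate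
27 | Mannich base (16-CH2NMe2; C16 epimers) | CN(C)CC1C(=O)[C@@]23CO[C@@H](OC)[C@@H]4C(C)(C)C[C@H](OC(C)=O)[C@H](OC(C)=O)[C@@]4(C)[C@]24O[C@@H]4C[C@@H]1C3 | intermediate
28 | methiodide of 27 | C[N+](C)(C)CC1C(=O)[C@@]23CO[C@@H](OC)[C@@H]4C(C)(C)C[C@H](OC(C)=O)[C@H](OC(C)=O)[C@@]4(C)[C@]24O[C@@H]4C[C@@H]1C3.[I-] | intermediate
29 | 16-methylene ketone, C6 methyl acetal | C=C1C(=O)[C@@]23CO[C@@H](OC)[C@@H]4C(C)(C)C[C@H](OC(C)=O)[C@H](OC(C)=O)[C@@]4(C)[C@]24O[C@@H]4C[C@@H]1C3 | intermediate
30 | CNP0224512.1 | C=C1C(=O)[C@@]23CO[C@@H](O)[C@@H]4C(C)(C)C[C@H](OC(C)=O)[C@H](OC(C)=O)[C@@]4(C)[C@]24O[C@@H]4C[C@@H]1C3 | target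

Total step count: 20. Longest linear sequence: 18 steps (steps 1–4 and 7–20).

**Steps most likely to fail**

Step 18. The chain may break down: tert-butoxyl may abstract the acetal or allylic ether C–H bonds instead of the formyl hydrogen, or the acyl radical may be quenched before it reaches the hindered C8. The fallback sets out from 25 and uses known reaction types only. Samarium diiodide with HMPA in THF should cleave the O–O bond and then effect a ketyl–olefin cyclisation onto C8 with β-elimination of the C11 oxygen, giving the C15 carbinol with a C9=C11 alkene F1. Dess–Martin oxidation gives the Δ9(11) 15-ketone F2. Epoxidation with dimethyldioxirane from the exo face of the bicyclo[3.2.1]octene (anti to the C15–C16 bridge) returns to 26.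

Step 9. The Lewis acid may divert the vinyl oxirane into hydride shift to an aldehyde, or the hydroperoxide may be captured at the tertiary C8 or with poor facial selectivity. The fallback sets out from 16. Lithium bromide and acetic acid in THF should open the vinyl oxirane in the 1,4 sense to the allylic bromide F3 (C11–Br, C7–OH). Silver triflate-assisted substitution with tert-butyl hydroperoxide in the presence of 2,6-di-tert-butylpyridine (a known route to allylic peroxides) then returns to 17, with the same axial preference trans to the C13 chain.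

Step 10. The hindered ester may be over-reduced to the diol, or the O–O bond may be attacked by hydride if the reduction has to be warmed. The fallback sets out from 17. Acid-catalysed lactonisation (CSA, toluene, 80 °C, removal of ethanol) gives the ε-lactone F4. One equivalent of DIBAL-H at −78 °C (or disiamylborane) then reduces the lactone to the lactol and returns to 18.

**Further compounds**

F1 | step 18 | C15 carbinol with C9=C11 alkene (C15 epimers) | C1C(O)[C@@]23CO[C@@H](OC)[C@@H]4C(C)(C)C[C@H](OC(C)=O)[C@H](OC(C)=O)[C@@]4(C)C2=CC[C@@H]1C3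
F2 | step 18 | Δ9(11) 15-ketone | C1C(=O)[C@@]23CO[C@@H](OC)[C@@H]4C(C)(C)C[C@H](OC(C)=O)[C@H](OC(C)=O)[C@@]4(C)C2=CC[C@@H]1C3
F3 | step 9 | allylic bromide (C11–Br, C8=C9, C7 CH2OH; C11 epimers) | CCOC(=O)[C@@H]1C(C)(C)CC=C[C@@]1(C)C1=C(CO)C[C@H](CCO[Si](c2ccccc2)(c2ccccc2)C(C)(C)C)CC1Br
F4 | step 10 | ε-lactone (C6 carbonyl closed onto the C7 oxygen) | O=C1OCC2=C([C@]3(C)C=CCC(C)(C)[C@@H]13)[C@H](OOC(C)(C)C)C[C@@H](CCO[Si](c4ccccc4)(c4ccccc4)C(C)(C)C)C2
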